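**Strategy.** Everything rests on growing, not cyclising, the oxepine ring (bridge O, C10, C1, C2, C3, C4, C5; germacrane numbering). Its C3=C4(CO2Me) unit, flanked by C2 and the oxygen-bearing C5, is the imprint of a propiolate. Methyl propiolate adds across the enol-ether bond C5=C2 of a 2,3-dihydrofuran (O, C5, C2, C1, C10) and the cyclobutene opens, inserting C3 and C4 with the ester in one operation while both ring-fusion isomers converge. The resulting cyclic β-alkoxy dienoate then accepts a samarium ketyl from C6, which closes the second oxepane, the C5–C6 bond and the lactone. The precursor is a 2,3-dihydrofuran whose side chain already carries C7 and C8, made from geraniol.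

Key step: step 9

Remark (numbering): germacrane labels are used throughout, also for acyclic precursors. C1–C10 is the carbocycle (C10 bears CH3), the ether O bridges C5 and C10, C15 is the ester carbon on C4, the lactone is C6–O–C12(=O)–C11(=C13)–C7, and C8 carries the ester oxygen. In the silyl ethers 18–23 the descriptor at C7 reads S only because of a CIP priority change.

Remark (assumption): the absolute sense of the reagent-controlled steps 5 and 14 is assigned by analogy with the established models; if the opposite sense is found, the antipodal boron reagent or ligand is used.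

**Step 1**
Reactants: 1 geraniol
Product: 2 (2S,3S)-2,3-epoxygeraniol
Conditions: Ti(OiPr)4 (5 mol%), L-(+)-diethyl tartrate (7 mol%), t-BuOOH, 4 Å MS, CH2Cl2, −20 °C
Reagents that add atoms: tert-butyl hydroperoxide, CC(C)(C)OO
Why: Sharpless asymmetric epoxidation of the allylic alcohol; with L-(+)-tartrate oxygen is delivered to the face that gives the (2S,3S)-epoxide, which fixes the tertiary C–O centre that becomes C10.

**Step 2**
Reactants: 2 (2S,3S)-2,3-epoxygeraniol
Product: 3 (3S)-3,7-dimethyloct-6-ene-1,3-diol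
Conditions: Red-Al, THF, 0 °C → rt
Reagents that add atoms: none
Why: Hydroxyl-directed hydride delivery opens the 2,3-epoxy alcohol at C2 (reductive epoxide opening to the 1,3-diol) and leaves the tertiary centre untouched.

**Step 3**
Reactants: 3 (3S)-3,7-dimethyloct-6-ene-1,3-diol
Product: 4 (3S)-3-hydroxy-3,7-dimethyloct-6-enal
Conditions: Dess–Martin periodinane, NaHCO3, CH2Cl2, 0 °C; used crude
Reagents that add atoms: none
Why: Dess–Martin oxidation can only touch the primary alcohol, and the bicarbonate buffer should suppress dehydration of the β-hydroxy aldehyde.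

**Step 4**
Reactants: 5 methyl 4-chloro-4-oxobutanoate; 6 2-methylpropane-2-thiol
Product: 7 S-tert-butyl 4-methoxy-4-oxobutanethioate
Conditions: pyridine, CH2Cl2, 0 °C → rt
Reagents that add atoms: none
Why: Acyl substitution of the acid chloride by the thiol (thioesterification); the methyl ester is not affected.

**Step 5**
Reactants: 4 (3S)-3-hydroxy-3,7-dimethyloct-6-enal; 7 S-tert-butyl 4-methoxy-4-oxobutanethioate
Product: 8 S-tert-butyl (2R,3R,5S)-3,5-dihydroxy-2-(2-methoxy-2-oxoethyl)-5,9-dimethyldec-8-enethioate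
Conditions: 7 (2.2 equiv), bis(menthylmethyl)boron bromide, Et3N, Et2O/CH2Cl2, 0 °C; then 4, −78 °C; pH 7 buffer/MeOH
Reagents that add atoms: none
Why: Reagent-controlled anti-selective boron aldol reaction: only the thioester is enolised, its E(O)-enol borinate reacts through a Zimmerman–Traxler chair to give the anti adduct, and the chiral ligands on boron select the aldehyde face so that C7 and C8 are set as 2R,3R independently of the remote C10 centre; the excess enolate compensates for the free tertiary hydroxyl.

**Step 6**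
Reactants: 8 the aldol adduct
Product: 9 S-tert-butyl (2R,3R,5S)-3-[(tert-butyldimethylsilyl)oxy]-5-hydroxy-2-(2-methoxy-2-oxoethyl)-5,9-dimethyldec-8-enethioate
Conditions: TBSOTf (1.1 equiv), 2,6-lutidine, CH2Cl2, −78 °C
Reagents that add atoms: tert-butyldimethylsilyl triflate, CC(C)(C)[Si](C)(C)OS(=O)(=O)C(F)(F)F
Why: Silyl ether formation at the secondary hydroxyl should be much faster than at the hindered tertiary one at −78 °C, which keeps the tertiary OH free for lactol formation.

**Step 7**
Reactants: 9 the C8 silyl ether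
Product: 11 S-tert-butyl (2R,3R)-3-[(tert-butyldimethylsilyl)oxy]-4-[(2S)-5-hydroxy-2-methyloxolan-2-yl]-2-(2-methoxy-2-oxoethyl)butanethioate (anomer mixture), via hydroxy aldehyde 10 (not isolated)
Conditions: O3, CH2Cl2, −78 °C; Me2S, −78 °C → rt
Reagents that add atoms: ozone, [O-][O+]=O
Why: Ozonolysis of the only C=C bond with reductive work-up gives the γ-hydroxy aldehyde, which should close spontaneously to the five-membered lactol through the tertiary hydroxyl; thioester and silyl ether are inert at −78 °C.

**Step 8**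
Reactants: 11 the lactol
Product: 13 S-tert-butyl (2R,3R)-3-[(tert-butyldimethylsilyl)oxy]-2-(2-methoxy-2-oxoethyl)-4-[(2S)-2-methyl-2,3-dihydrofuran-2-yl]butanethioate, via lactol mesylate 12 (not isolated)
Conditions: MsCl, Et3N, CH2Cl2, −40 °C → 40 °C
Reagents that add atoms: none
Why: Mesylation of the anomeric hydroxyl and base-mediated loss of methanesulfonate through the oxocarbenium ion should give the 2,3-dihydrofuran (glycal-type elimination); no stereocentre is involved.

**Step 9**
Reactants: 13 the 2,3-dihydrofuran; 14 methyl propiolate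
Product: 16 S-tert-butyl (2R,3R)-3-[(tert-butyldimethylsilyl)oxy]-4-[(2S)-6-(methoxycarbonyl)-2-methyl-2,3-dihydrooxepin-2-yl]-2-(2-methoxy-2-oxoethyl)butanethioate, via cyclobutene adduct 15 (not isolated)
Conditions: 14 (3 equiv), Me2AlCl (2.5 equiv), CH2Cl2, −78 → −20 °C; aqueous work-up; then toluene, 100 °C
Reagents that add atoms: none
Why: The Lewis acid activates the propiolate, the nucleophilic enol-ether carbon C2 adds to its β-carbon (the future C3) and the allenolate closes through C4 onto the oxocarbenium carbon C5, a stepwise formal [2+2] cycloaddition of the kind established for enol ethers, silyl enol ethers and enamines with acetylenic esters. The 2-oxabicyclo[3.2.0]hept-6-ene then opens thermally across the ring-fusion bond C5–C2 (4π electrocyclic opening assisted by the push of the ring oxygen and the pull of the ester, the classical two-carbon ring enlargement), which turns the five-membered ring O–C5–C2–C1–C10 into the seven-membered ring O–C5–C4–C3–C2–C1–C10. The only ring closed is the transient cyclobutene, by ionic 4-exo closure of the zwitterion; the seven-membered ring is not closed but arises by ring opening of the bicycle. No new stereocentre survives, because both ring-fusion centres of the two cis-fused diastereomeric cyclobutenes become sp2, so the mixture converges on one dienoate while C7, C8 and C10 stay untouched. The step needs the regiochemistry C2–C3/C5–C4, which the polarisation of the enol ether (nucleophilic at C2) and of the propiolate (electrophilic at its β-carbon) secures, and chemoselectivity for the enol ether, since thioester, ester and silyl ether only coordinate the Lewis acid.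

**Step 10**
Reactants: 16 the dihydrooxepine thioester
Product: 17 methyl (3R,4R)-4-[(tert-butyldimethylsilyl)oxy]-3-formyl-5-[(2S)-6-(methoxycarbonyl)-2-methyl-2,3-dihydrooxepin-2-yl]pentanoate
Conditions: DIBAL-H (1.1 equiv), CH2Cl2, −78 °C; Rochelle salt
Reagents that add atoms: none
Why: DIBAL-H reduction of the thioester should stop at the aldehyde through the tetrahedral thiohemiacetal aluminate, the thioester being more electrophilic than the saturated methyl ester and the push–pull (vinylogous carbonate) ester; C7 should not epimerise under these non-basic conditions.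

**Step 11**
Reactants: 17 the C6 aldehyde
Product: 20 methyl (5R,6S,7S,8R,10S)-8-[(tert-butyldimethylsilyl)oxy]-5,10-epoxy-13-norgermacr-3-en-12,6-olid-15-oate, via hydroxy diester 18 (not isolated), via deconjugated lactone 19 (not isolated)
Conditions: SmI2 (2.5 equiv), MeOH (4 equiv), THF, 0 °C; then DBU (0.2 equiv), CH2Cl2, rt
Reagents that add atoms: none
Why: SmI2-mediated ketyl–olefin cyclisation onto a β-alkoxyacrylate (7-exo): the C6 ketyl can reach C5 only from the face of its C9–C8–C7 tether, which fixes C5 as the cis-bridged centre, and a chair-like Sm(III) chelate between ketyl oxygen and the C15 ester carbonyl with the C7 and C8 substituents pseudo-equatorial should place O6 trans to C4 (6S); the samarium dienolate is protonated, the C6 alkoxide closes the γ-lactone on the C12 ester, and DBU moves the double bond into conjugation (C3=C4).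

**Step 12**
Reactants: 20 the saturated lactone
Product: 23 methyl (5R,6S,7S,8R,10S)-8-[(tert-butyldimethylsilyl)oxy]-5,10-epoxygermacra-3,11(13)-dien-12,6-olid-15-oate, via Mannich base 21 (not isolated), via ammonium iodide 22 (not isolated)
Conditions: LDA, THF, −78 °C; Eschenmoser's salt, −78 °C → rt; MeI, MeOH, rt; aq. NaHCO3, CH2Cl2
Reagents that add atoms: Eschenmoser's salt (N,N-dimethylmethyleneiminium iodide), C=[N+](C)C.[I-]
Why: The lactone enolate (C11, the most acidic C–H) undergoes a Mannich reaction, and quaternisation followed by Hofmann-type elimination gives the exocyclic methylene (α-methylenation); no stereocentre is formed or touched.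

**Step 13**
Reactants: 23 the α-methylene lactone silyl ether
Product: 24 methyl (5R,6S,7R,8R,10S)-8-hydroxy-5,10-epoxygermacra-3,11(13)-dien-12,6-olid-15-oate
Conditions: HF·pyridine, THF/pyridine, 0 °C → rt
Reagents that add atoms: none
Why: Acidic fluoride cleaves the secondary silyl ether without base, so neither conjugate addition to the α-methylene lactone nor translactonisation to the C8 oxygen should occur.

**Step 14**
Reactants: 25 2-methyl-2-vinyloxirane (racemic); 26 4-methoxybenzyl alcohol
Product: 27 (2S)-2-[(4-methoxybenzyl)oxy]-2-methylbut-3-en-1-ol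
Conditions: Pd2(dba)3·CHCl3 (1 mol%), (R,R)-N,N'-(cyclohexane-1,2-diyl)bis[2-(diphenylphosphino)benzamide] (3 mol%), Et3B (1 mol%), CH2Cl2, rt
Reagents that add atoms: none
Why: Palladium-catalysed dynamic kinetic asymmetric allylic etherification of the racemic vinyl epoxide: the boron co-catalyst delivers the alcohol to the tertiary allyl terminus and the chiral diphosphine, acting on rapidly interconverting π-allyl complexes, sets the quaternary centre as S.

**Step 15**
Reactants: 27 the PMB ether alcohol
Product: 28 (2S)-2-[(4-methoxybenzyl)oxy]-2-methylbut-3-enoic acid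
Conditions: TEMPO (cat.), NaClO2, NaOCl (cat.), MeCN/phosphate buffer pH 6.7, 35 °C
Reagents that add atoms: sodium chlorite, [Na+].[O-]Cl=O
Why: TEMPO-catalysed oxidation with chlorite as terminal oxidant takes the primary alcohol through the aldehyde to the acid; the quaternary stereocentre cannot epimerise and the PMB ether and vinyl group are tolerated.

**Step 16**
Reactants: 24 the C8 alcohol; 28 the PMB-protected acid
Product: 30 the 8-O-[(2S)-2-[(4-methoxybenzyl)oxy]-2-methylbut-3-enoyl] ester of 24, via mixed anhydride 29 (not isolated)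
Conditions: 28, 2,4,6-trichlorobenzoyl chloride, Et3N, THF, rt; then 24, DMAP, toluene, rt → 40 °C
Reagents that add atoms: none
Why: Yamaguchi esterification: DMAP attacks the mixed anhydride at the aliphatic carbonyl and the acyl group is transferred to the C8 hydroxyl with retention at C8; the acid has no α-hydrogen and cannot epimerise.

**Step 17**
Reactants: 30 the PMB-protected ester
Product: 31 target, methyl (5R,6S,7R,8R,10S)-8-{[(2S)-2-hydroxy-2-methylbut-3-enoyl]oxy}-5,10-epoxygermacra-3,11(13)-dien-12,6-olid-15-oate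
Conditions: DDQ, CH2Cl2/pH 7 buffer, 0 °C → rt
Reagents that add atoms: none
Why: Oxidative PMB ether cleavage by DDQ (hydride abstraction, hydrolysis of the oxocarbenium ion) frees the tertiary alcohol; the electron-poor alkenes are not affected.

**Compound list**

1 | geraniol, (2E)-3,7-dimethylocta-2,6-dien-1-ol | CC(C)=CCC/C(C)=C/CO | starting material
2 | (2S,3S)-2,3-epoxygeraniol | OC[C@@H]1O[C@@]1(C)CCC=C(C)C | intermediate
3 | (3S)-3,7-dimethyloct-6-ene-1,3-diol | OCC[C@](O)(C)CCC=C(C)C | intermediate
4 | (3S)-3-hydroxy-3,7-dimethyloct-6-enal | O=CC[C@](O)(C)CCC=C(C)C | intermediate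
5 | methyl 4-chloro-4-oxobutanoate | COC(=O)CCC(Cl)=O | starting material
6 | 2-methylpropane-2-thiol | CC(C)(C)S | starting material
7 | S-tert-butyl 4-methoxy-4-oxobutanethioate | COC(=O)CCC(=O)SC(C)(C)C | intermediate
8 | S-tert-butyl (2R,3R,5S)-3,5-dihydroxy-2-(2-methoxy-2-oxoethyl)-5,9-dimethyldec-8-enethioate | CC(C)(C)SC(=O)[C@H](CC(=O)OC)[C@H](O)C[C@](O)(C)CCC=C(C)C | intermediate
9 | 3-O-TBS ether of 8 | CC(C)(C)SC(=O)[C@H](CC(=O)OC)[C@H](O[Si](C)(C)C(C)(C)C)C[C@](O)(C)CCC=C(C)C | intermediate
10 | S-tert-butyl (2R,3R,5S)-3-[(tert-butyldimethylsilyl)oxy]-5-hydroxy-2-(2-methoxy-2-oxoethyl)-5-methyl-8-oxooctanethioate (open hydroxy aldehyde) | CC(C)(C)SC(=O)[C@H](CC(=O)OC)[C@H](O[Si](C)(C)C(C)(C)C)C[C@](O)(C)CCC=O | intermediate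
11 | S-tert-butyl (2R,3R)-3-[(tert-butyldimethylsilyl)oxy]-4-[(2S)-5-hydroxy-2-methyloxolan-2-yl]-2-(2-methoxy-2-oxoethyl)butanethioate (lactol, anomer mixture) | CC(C)(C)SC(=O)[C@H](CC(=O)OC)[C@H](O[Si](C)(C)C(C)(C)C)C[C@]1(C)CCC(O)O1 | intermediate
12 | anomeric methanesulfonate of 11 | CC(C)(C)SC(=O)[C@H](CC(=O)OC)[C@H](O[Si](C)(C)C(C)(C)C)C[C@]1(C)CCC(OS(C)(=O)=O)O1 | intermediate
13 | S-tert-butyl (2R,3R)-3-[(tert-butyldimethylsilyl)oxy]-2-(2-methoxy-2-oxoethyl)-4-[(2S)-2-methyl-2,3-dihydrofuran-2-yl]butanethioate | CC(C)(C)SC(=O)[C@H](CC(=O)OC)[C@H](O[Si](C)(C)C(C)(C)C)C[C@]1(C)CC=CO1 | intermediate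
14 | methyl propiolate | C#CC(=O)OC | starting material
15 | S-tert-butyl (2R,3R)-3-[(tert-butyldimethylsilyl)oxy]-4-[(3S)-7-(methoxycarbonyl)-3-methyl-2-oxabicyclo[3.2.0]hept-6-en-3-yl]-2-(2-methoxy-2-oxoethyl)butanethioate (cis-fused, both ring-fusion diastereomers) | CC(C)(C)SC(=O)[C@H](CC(=O)OC)[C@H](O[Si](C)(C)C(C)(C)C)C[C@]1(C)CC2C=C(C(=O)OC)C2O1 | intermediate
16 | S-tert-butyl (2R,3R)-3-[(tert-butyldimethylsilyl)oxy]-4-[(2S)-6-(methoxycarbonyl)-2-methyl-2,3-dihydrooxepin-2-yl]-2-(2-methoxy-2-oxoethyl)butanethioate | CC(C)(C)SC(=O)[C@H](CC(=O)OC)[C@H](O[Si](C)(C)C(C)(C)C)C[C@]1(C)CC=CC(C(=O)OC)=CO1 | intermediate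
17 | methyl (3R,4R)-4-[(tert-butyldimethylsilyl)oxy]-3-formyl-5-[(2S)-6-(methoxycarbonyl)-2-methyl-2,3-dihydrooxepin-2-yl]pentanoate | O=C[C@H](CC(=O)OC)[C@H](O[Si](C)(C)C(C)(C)C)C[C@]1(C)CC=CC(C(=O)OC)=CO1 | intermediate
18 | bicyclic hydroxy diester: 5,10-ether-bridged C1–C10 ring with C2=C3, C4-H/CO2Me (both C4 epimers), C6-OH, C7-CH2CO2Me, C8-OTBS, C10-CH3; 5R,6S,7S,8R,10S | CC(C)(C)[Si](C)(C)O[C@@H]1C[C@]2(C)CC=CC(C(=O)OC)[C@@H](O2)[C@@H](O)[C@@H]1CC(=O)OC | intermediate
19 | deconjugated lactone: as 20 but C2=C3 and C4-H (both C4 epimers) | CC(C)(C)[Si](C)(C)O[C@@H]1C[C@]2(C)CC=CC(C(=O)OC)[C@@H](O2)[C@H]2OC(=O)C[C@@H]21 | intermediate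
20 | methyl (5R,6S,7S,8R,10S)-8-[(tert-butyldimethylsilyl)oxy]-5,10-epoxy-13-norgermacr-3-en-12,6-olid-15-oate (trans-fused γ-lactone, C11 = CH2) | CC(C)(C)[Si](C)(C)O[C@@H]1C[C@]2(C)CCC=C(C(=O)OC)[C@@H](O2)[C@H]2OC(=O)C[C@@H]21 | intermediate
21 | 11-(dimethylaminomethyl) derivative of 20 (Mannich base, C11 epimers) | CC(C)(C)[Si](C)(C)O[C@@H]1C[C@]2(C)CCC=C(C(=O)OC)[C@@H](O2)[C@H]2OC(=O)C(CN(C)C)[C@@H]21 | intermediate
22 | trimethylammonium iodide of 21 | CC(C)(C)[Si](C)(C)O[C@@H]1C[C@]2(C)CCC=C(C(=O)OC)[C@@H](O2)[C@H]2OC(=O)C(C[N+](C)(C)C)[C@@H]21.[I-] | intermediate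
23 | methyl (5R,6S,7S,8R,10S)-8-[(tert-butyldimethylsilyl)oxy]-5,10-epoxygermacra-3,11(13)-dien-12,6-olid-15-oate | CC(C)(C)[Si](C)(C)O[C@@H]1C[C@]2(C)CCC=C(C(=O)OC)[C@@H](O2)[C@H]2OC(=O)C(=C)[C@@H]21 | intermediate
24 | methyl (5R,6S,7R,8R,10S)-8-hydroxy-5,10-epoxygermacra-3,11(13)-dien-12,6-olid-15-oate | O[C@@H]1C[C@]2(C)CCC=C(C(=O)OC)[C@@H](O2)[C@H]2OC(=O)C(=C)[C@@H]21 | intermediate
25 | 2-methyl-2-vinyloxirane (racemic) | C=CC1(C)CO1 | starting material
26 | 4-methoxybenzyl alcohol | COc1ccc(CO)cc1 | starting material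
27 | (2S)-2-[(4-methoxybenzyl)oxy]-2-methylbut-3-en-1-ol | C=C[C@](C)(OCc1ccc(OC)cc1)CO | intermediate
28 | (2S)-2-[(4-methoxybenzyl)oxy]-2-methylbut-3-enoic acid | C=C[C@](C)(OCc1ccc(OC)cc1)C(=O)O | intermediate
29 | mixed anhydride of 28 with 2,4,6-trichlorobenzoic acid | C=C[C@](C)(OCc1ccc(OC)cc1)C(=O)OC(=O)c1c(Cl)cc(Cl)cc1Cl | intermediate
30 | 8-O-[(2S)-2-[(4-methoxybenzyl)oxy]-2-methylbut-3-enoyl] ester of 24 | C=C[C@](C)(OCc1ccc(OC)cc1)C(=O)O[C@@H]1C[C@]2(C)CCC=C(C(=O)OC)[C@@H](O2)[C@H]2OC(=O)C(=C)[C@@H]21 | intermediate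
31 | methyl (5R,6S,7R,8R,10S)-8-{[(2S)-2-hydroxy-2-methylbut-3-enoyl]oxy}-5,10-epoxygermacra-3,11(13)-dien-12,6-olid-15-oate | C=C[C@](C)(O)C(=O)O[C@@H]1C[C@]2(C)CCC=C(C(=O)OC)[C@@H](O2)[C@H]2OC(=O)C(=C)[C@@H]21 | target

**Step count.** Total: 17 steps. Longest linear sequence: 14 steps (1–3, 5–13, 16, 17).

**Steps most likely to fail**

Step 9 (key step). The Lewis acid may oligomerise or hydrolyse the acid-sensitive dihydrofuran faster than the cycloaddition proceeds, or the cyclobutene may not open cleanly. The fallback sets out from 13 and builds the same cyclobutene without a Lewis acid by a ketene route. (Methoxycarbonyl)ketene, generated in situ from methyl 3-chloro-3-oxopropanoate and Et3N in CH2Cl2 at 0 °C, should add thermally to the enol ether in a [2+2] cycloaddition, ketene carbonyl carbon to C2, to give the cyclobutanone β-keto ester F1. NaBH4 in MeOH at −78 °C should reduce the ketone to the β-hydroxy ester F2. Mesylation and elimination (MsCl, Et3N, CH2Cl2, 0 °C → rt) should then give the cyclobutene, at which point the fallback is back on the route at 15. Heating in toluene at 100 °C gives 16 as in step 9.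

Step 11. Simple reduction or pinacol coupling of the aldehyde may outrun the seven-membered ring closure, and the samarium dienolate may expel the C5 ether oxygen before it is protonated. The fallback sets out from 17 and uses a neutral radical chain instead of electron transfer. With Bu3SnH and AIBN in benzene at 80 °C the O-stannyl ketyl radical should add to C5, the allylic radical abstracts hydrogen from the stannane, and the tin alkoxide lactonises on the C12 ester. Brief treatment with DBU brings the double bond into conjugation, and the fallback is back on the route at 20. No new compound arises.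

Step 5. The free tertiary hydroxyl may protonate the enol borinate, and anti or facial selectivity may be low with this aldehyde. The fallback sets out from 4 and separates the two stereocentres. A catalytic asymmetric Mukaiyama aldol reaction with the trimethylsilyl ketene S,O-acetal of S-tert-butyl thioacetate (chiral Ti(IV) Lewis acid, Et2O, −10 °C, desilylating work-up) should set C8 and give S-tert-butyl (3R,5S)-3,5-dihydroxy-5,9-dimethyldec-8-enethioate F3. Fráter–Seebach alkylation then sets C7: LDA (3.3 equiv) in THF at −78 → −20 °C deprotonates both hydroxyls and the thioester α-carbon, and methyl bromoacetate should enter anti to the C8 alkoxide. This gives 8, where the fallback is back on the route.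

**Further compounds**

F1 | step 9 | S-tert-butyl (2R,3R)-3-[(tert-butyldimethylsilyl)oxy]-4-[(3S)-7-(methoxycarbonyl)-3-methyl-6-oxo-2-oxabicyclo[3.2.0]heptan-3-yl]-2-(2-methoxy-2-oxoethyl)butanethioate | CC(C)(C)SC(=O)[C@H](CC(=O)OC)[C@H](O[Si](C)(C)C(C)(C)C)C[C@]1(C)CC2C(=O)C(C(=O)OC)C2O1
F2 | step 9 | S-tert-butyl (2R,3R)-3-[(tert-butyldimethylsilyl)oxy]-4-[(3S)-6-hydroxy-7-(methoxycarbonyl)-3-methyl-2-oxabicyclo[3.2.0]heptan-3-yl]-2-(2-methoxy-2-oxoethyl)butanethioate | CC(C)(C)SC(=O)[C@H](CC(=O)OC)[C@H](O[Si](C)(C)C(C)(C)C)C[C@]1(C)CC2C(O)C(C(=O)OC)C2O1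
F0 | step 11 | none | none
F3 | step 5 | S-tert-butyl (3R,5S)-3,5-dihydroxy-5,9-dimethyldec-8-enethioate | CC(C)(C)SC(=O)C[C@H](O)C[C@](O)(C)CCC=C(C)C
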